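The readings are calculated with made-up constants; noise was put on by code.

In a one-step world, first order in substrate and with partner fixed, the fraction turned over in a given time is the same at any charge, so an order of 1 is the zero of the scale.

| flask | substrate | partner | remark | time |
|---|---|---|---|---|
| Wednesday's | 20 mM | 60 mM | run made earlier |  |
| Friday's | 13 mM | 60 mM | run made earlier |  |
| Thursday's | 30 mM | 60 mM | run made earlier |  |
| red | 20 mM | 60.0 mM (fed, over 40.0 min) | all but partner at the start; partner goes in evenly over 40.0 min, the run ends at 80 min | 80 min |
| teal | 20 mM | 60.0 mM | one stirred flow tank at steady state, fed with the mixture as stated, mean residence time 80 min |  |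
| green | 20 mM | 60.0 mM | a closed flask charged with all of it at once and left for 80 min | 80 min |
| violet | 20 mM (fed, over 40.0 min) | 60.0 mM | all but substrate at the start; substrate goes in evenly over 40.0 min, the run ends at 80 min | 80 min |

| run | time / min | target / % | substrate / % |
|---|---|---|---|
| Wednesday's | 15.0 | 23 | 80 |
| Wednesday's | 30.0 | 36 | 65 |
| Wednesday's | 50.0 | 49 | 52 |
| Wednesday's | 60.0 | 54 | 46 |
| Wednesday's | 80.0 | 64 | 36 |
| Friday's | 12.0 | 21 | 78 |
| Friday's | 25.0 | 40 | 61 |
| Friday's | 40.0 | 51 | 47 |
| Friday's | 50.0 | 61 | 38 |
| Friday's | 60.0 | 65 | 35 |
| Thursday's | 6.00 | 7 | 92 |
| Thursday's | 15.0 | 18 | 82 |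
| Thursday's | 30.0 | 32 | 70 |
| Thursday's | 50.0 | 39 | 60 |
| Thursday's | 60.0 | 47 | 54 |

(readings scatter by 1.5 percentage points)

* the set-up with the highest amount of target at the outlet or at the end, in percent of the substrate put in ("none" if the first two lie within 2 percentage points) (red / teal / green / violet / none)
* amount of target at the outlet or at the end, in percent of the substrate put in, red
* amount of target at the outlet or at the end, in percent of the substrate put in, teal
* amount of target at the outlet or at the end, in percent of the substrate put in, green
* amount of target at the outlet or at the end, in percent of the substrate put in, violet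

- the stated concentrations are those of everything mixed, before any reaction; amounts are the same in each set-up
- the feed brings no volume worth counting
- the earlier runs were made in a closed, stirred flask

Two ways read the order. The first goes across runs at early readings, all with 60 mM of partner. The fractional rate f is ln(1/fraction of substrate left) divided by time. It is 0.0207 min⁻¹ in Friday's run at 12.0 min and 0.0132 min⁻¹ in Thursday's at 15.0 min, so it is higher at 13 mM than at 30 mM. The charge order n, one minus ln(ratio of f) over ln(ratio of charges), the usual order in concentration, reads 0.464, with the scatter of the readings in it.

The second way stays inside Wednesday's run. Substrate falls by 0.0133 min⁻¹ of the charge early, at a mean of 90.0 % left, and by 0.00533 min⁻¹ late, at a mean of 44.0 %. That gives an order in time of 1.28, and the two ways part.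

The clock way is the one that cheats. With n as read, substrate explains a rate ratio of 1.39 out of 2.50, which leaves a factor of 1.79. Partner taken by target supplies 1.18. This reckoning therefore expects partner to wear away beyond what target takes, and expects green, Wednesday's recipe, to read 64 %.

The forecast reads the fall of f with charge differently, as “inhibition by substrate and product together”. It gives red 55 %, teal 49.5 %, green 64 % and violet 56 %, with green best.

The flasks give red 58.4 %, teal 50.3 %, green 63.5 % and violet 51.3 %, with green best.

    substrate + partner → target, rate k1*[substrate]^0.5*[partner] (k = 0.0430 M⁻⁰·⁵ min⁻¹)
    2 partner → homo dimer (k = 0.150 M⁻¹ min⁻¹)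

In green, partner stands at 32 % of its charge at 80.0 min, with 14.2 mM of homo dimer formed. With the loss of partner to homo dimer taken away, green gives 84.5 % of target instead of 63.5 %, and with that loss in place but the reading put ten times later it gives >99.9 %, so the shortfall comes from the two together. Carried to red's recipe with 80 mM of substrate, n scales f by 0.476, so red's 58.4 % of target becomes an estimated 34.1 %. That flask stores 28.8 % of target, at 0.750 equiv of partner.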